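(All runs come from a simulation for substances that don't exist; the scatter is artificial.)

I start from the rate constants and keep their ratios. If each exchange is second order in E and uses one E, dividing the rate of Z by the rate of E use removes time and the level of E, so Z follows one curve in ν, the E used per X charged (the mean degree of substitution).

| flask | X | E | remark | time |
|---|---|---|---|---|
| autumn | 0.75 M | 3 M | run made earlier |  |
| flask | 1.5 M | 3.00 M |  | 2.5 min |

- autumn (time / s: Z / %, D / %): 10.0: 42.6, 3.3; 20.0: 55.4, 8.5; 30.0: 55.5, 8.9; 60.0: 43.7, 10.6; 120: 22.3, 9.3

(scatter of a reading: 1 percentage point)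

- equivalents of E to X, everything else as given, that leave most Z at 2.5 min
- the amount of Z then, in percent of the X charged
- the amount of Z with the amounts as given



1. I first ask what an error in the absolute constants costs, and it shifts when a flask moves along that curve, not the curve itself; I can bear much of this, because the autumn readings of Z stand level at 20.0 s and 30.0 s, earlier than the asked 2.5 min, from the same E.

2. An error in the peak height passes straight into the best Z, so this number must be good; I read P = 55.5% at 30.0 s, level within the scatter of 1 percentage point with the 55.4% before it.

3. An error in D counts twice in the position of the peak, ν_p, the exchanges seen per X at that reading, Z plus two for each D, which gives 0.733, an estimate that I take to be low, as Z + D falls in the later autumn readings and any unseen forms go uncounted.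

This flask charges 2.00 E per X, more than ν_p, so I expect it past the peak, and the best charge somewhat above ν_p with Z near P.

The forecast says 1.1 equiv, 57% and 43%, its best charge “with E nearly exhausted at the end”; its peak stands above my P.

    Z + E ⇌ G + D (K = 2.80, k = 0.00941 M⁻¹ s⁻¹)
    X + E ⇌ G + Z (K = 47.2, k = 0.0249 M⁻¹ s⁻¹)
    D + E ⇌ G + L (K = 54.9, k = 0.0390 M⁻¹ s⁻¹)
    D ⇌ Q (K = 0.560, k = 0.598 s⁻¹)

The flask gives 1.18 equiv, 55.5% and, as charged, 43.3%, so the given charge costs 12 points of Z. In the flask 12% of E remains at 2.50 min, so ν = 1.77, beyond ν_p. The neighbour with 0.60 M of X keeps 47% of its E, so ν = 2.63, further along than the flask; there L holds 77.7% of the X and Z is down to 13.5%.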